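**Retrosynthetic overview**
- The C1 carbinol goes back to the enone (last step, CBS reduction). The butenolide (second ring) goes back to a C6 acrylate and a C7 ketone: intramolecular Baylis–Hillman closure, then a 1,3-acetoxy shift puts the acetate on C13 and the alkene at C7=C11.
- Key disconnection: the ten-membered carbocycle (first ring) is cut at C8–C9. A C8 α-keto radical closes onto a 2-(sulfonylmethyl)enone by radical allyl transfer, which also creates the exocyclic methylene.
- Open chain: C5–C6 by carbonylative Sonogashira coupling of a (Z)-vinyl iodide (the inserted carbonyl is C6) and Alpine-Borane reduction (C6 stereocentre); C2–C3 by a boron aldol (C3 stereocentre).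
- Ring order: carbocycle first, lactone second.

Assumption: all five starting materials are taken as catalogue compounds; atom labels C1 to C15 follow germacrane numbering (C1 carbinol, C3 acetoxy carbon, C6 lactone carbinol, C12 lactone carbonyl, C13 acetoxymethyl, C14 exocyclic methylene, C15 methyl).

**Route**

Step 1
Reactants: 1 3-(hydroxymethyl)but-3-en-2-one
Product: 3 3-[(methanesulfonyl)methyl]but-3-en-2-one, via 3-(bromomethyl)but-3-en-2-one 2 (not isolated)
Conditions: PBr3 (0.4 equiv), Et2O, 0 °C; then MeSO2Na, MeOH, 25 °C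
Reagents that add atoms: sodium methanesulfinate CS(=O)[O-].[Na+]
Why: PBr3 turns the primary allylic alcohol into the allylic bromide and the sulfinate displaces it (SN2 or SN2′ give the same product) in a standard sulfinate alkylation, installing the sulfonyl group that later leaves as a radical; no stereocentre.

Step 2
Reactants: 4 (2Z)-3-iodo-2-methylprop-2-en-1-ol
Product: 5 (2Z)-3-iodo-2-methylprop-2-enal
Conditions: MnO2 (15 equiv), CH2Cl2, 25 °C, dark
Reagents that add atoms: none
Why: MnO2 allylic oxidation stops at the aldehyde and leaves the (Z)-iodoalkene geometry untouched when run in the dark.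

Step 3
Reactants: 3 3-[(methanesulfonyl)methyl]but-3-en-2-one, 5 (2Z)-3-iodo-2-methylprop-2-enal
Product: 6 (1Z,3S)-3-hydroxy-1-iodo-6-[(methanesulfonyl)methyl]-2-methylhepta-1,6-dien-5-one
Conditions: 3, (+)-Ipc2BCl, iPr2NEt, Et2O, −78 °C; then 5, −78 to −25 °C; H2O2, MeOH, pH 7 buffer, 0 °C
Reagents that add atoms: none
Why: Paterson boron aldol: the diisopinocampheylboron enolate formed at the methyl group of 3 attacks the Si face of enal 5 under reagent control, which sets C3 as S.

Step 4
Reactants: 6 (1Z,3S)-3-hydroxy-1-iodo-6-[(methanesulfonyl)methyl]-2-methylhepta-1,6-dien-5-one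
Product: 7 (1Z,3S)-1-iodo-6-[(methanesulfonyl)methyl]-2-methyl-5-oxohepta-1,6-dien-3-yl acetate
Conditions: Ac2O, pyridine, DMAP (5 mol %), CH2Cl2, 0 °C
Reagents that add atoms: acetic anhydride CC(=O)OC(C)=O
Why: DMAP-catalysed acetylation gives the C3 acetate of the target and removes the free hydroxyl before it can add to the enone.

Step 5
Reactants: 7 (1Z,3S)-1-iodo-6-[(methanesulfonyl)methyl]-2-methyl-5-oxohepta-1,6-dien-3-yl acetate, 8 ethynyltrimethylsilane, 9 carbon monoxide
Product: 10 (4Z,6S)-9-[(methanesulfonyl)methyl]-5-methyl-3,8-dioxo-1-(trimethylsilyl)deca-4,9-dien-1-yn-6-yl acetate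
Conditions: PdCl2(PPh3)2 (5 mol %), CuI (2 mol %), Et3N, THF, CO (1 atm), 25 °C
Reagents that add atoms: none
Why: Carbonylative Sonogashira coupling: oxidative addition of palladium into the C–I bond with retention of the Z geometry, CO insertion and alkynyl transfer give the ynone, the inserted CO becoming C6.

Step 6
Reactants: 10 (4Z,6S)-9-[(methanesulfonyl)methyl]-5-methyl-3,8-dioxo-1-(trimethylsilyl)deca-4,9-dien-1-yn-6-yl acetate
Product: 11 (3R,4Z,6S)-3-hydroxy-9-[(methanesulfonyl)methyl]-5-methyl-8-oxo-1-(trimethylsilyl)deca-4,9-dien-1-yn-6-yl acetate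
Conditions: (R)-Alpine-Borane (2 equiv), neat, 25 °C, 48 h; then MeCHO; ethanolamine
Reagents that add atoms: none
Why: Midland reduction with Alpine-Borane is selective for the alkynyl ketone and transfers hydride through a boat transition state with the slim alkynyl group in the crowded position, which gives the (R)-carbinol at C6.

Step 7
Reactants: 11 (3R,4Z,6S)-3-hydroxy-9-[(methanesulfonyl)methyl]-5-methyl-8-oxo-1-(trimethylsilyl)deca-4,9-dien-1-yn-6-yl acetate, 12 acryloyl chloride
Product: 13 (3R,4Z,6S)-6-acetoxy-9-[(methanesulfonyl)methyl]-5-methyl-8-oxo-1-(trimethylsilyl)deca-4,9-dien-1-yn-3-yl prop-2-enoate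
Conditions: iPr2NEt, CH2Cl2, −40 to 0 °C
Reagents that add atoms: none
Why: Acylation with the acid chloride puts the three lactone carbons C11 to C13 on the C6 oxygen without touching the stereocentre.

Step 8
Reactants: 13 (3R,4Z,6S)-6-acetoxy-9-[(methanesulfonyl)methyl]-5-methyl-8-oxo-1-(trimethylsilyl)deca-4,9-dien-1-yn-3-yl prop-2-enoate
Product: 15 (3R,4Z,6S)-6-acetoxy-1-bromo-9-[(methanesulfonyl)methyl]-5-methyl-2,8-dioxodeca-4,9-dien-3-yl prop-2-enoate, via bromoalkyne 14 (not isolated)
Conditions: NBS, AgNO3 (10 mol %), acetone, 25 °C, dark; then (Ph3P)AuNTf2 (3 mol %), H2O (5 equiv), 25 °C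
Reagents that add atoms: N-bromosuccinimide O=C1CCC(=O)N1Br; water O
Why: Silver-catalysed bromodesilylation gives bromoalkyne 14, and gold-catalysed hydration, steered by the bromine and the neighbouring ester carbonyl, places the oxygen on C7 to give the α-bromoketone that is the radical precursor; C6 is not touched.

Step 9
Reactants: 15 (3R,4Z,6S)-6-acetoxy-1-bromo-9-[(methanesulfonyl)methyl]-5-methyl-2,8-dioxodeca-4,9-dien-3-yl prop-2-enoate
Product: 16 (1R,2Z,4S)-4-acetoxy-3-methyl-7-methylidene-6,10-dioxocyclodec-2-en-1-yl prop-2-enoate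
Conditions: (Bu3Sn)2 (1.5 equiv), hν (300 W sunlamp), PhH, 80 °C, 0.002 M, slow addition of 15
Reagents that add atoms: none
Why: Proposed new method: Bu3Sn• from the ditin abstracts bromine from 15; the C8 α-keto radical has no hydrogen donor to quench it and no fast small-ring path (only 4-exo or 5-endo onto C4=C5), so it adds 10-endo to the unsubstituted CH2 terminus of the 2-(sulfonylmethyl)enone, and the tertiary C10 radical expels MeSO2• to form the exocyclic methylene while MeSO2• takes tin from the ditin to carry the chain; the closest known reactions are the Keck radical allylation of α-halo ketones with allyl stannanes or allyl sulfones and endo radical macrocyclisation onto enones, and no stereocentre is formed.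

Step 10
Reactants: 16 (1R,2Z,4S)-4-acetoxy-3-methyl-7-methylidene-6,10-dioxocyclodec-2-en-1-yl prop-2-enoate
Product: 17 (3S,4Z,6R)-3-acetoxy-7-hydroxy-1-oxogermacra-4,10(14),11(13)-trien-12,6-olide (C7 epimers)
Conditions: PMe3 (0.3 equiv), t-BuOH/THF, 25 °C
Reagents that add atoms: none
Why: Intramolecular Morita–Baylis–Hillman reaction: the phosphonium enolate of the acrylate adds to the activated C7 ketone and closes the five-membered lactone, while the α-substituted C1 enone is a poor Baylis–Hillman partner; the new C7 stereocentre is lost in the next step.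

Step 11
Reactants: 17 (3S,4Z,6R)-3-acetoxy-7-hydroxy-1-oxogermacra-4,10(14),11(13)-trien-12,6-olide (C7 epimers)
Product: 18 (3S,4Z,6R)-3,13-diacetoxy-1-oxogermacra-4,7(11),10(14)-trien-12,6-olide
Conditions: Ac2O, TMSOTf (5 mol %), CH2Cl2, −40 to −20 °C
Reagents that add atoms: acetic anhydride CC(=O)OC(C)=O
Why: Acetylation of the tertiary allylic alcohol and Lewis-acid catalysed 1,3-acetoxy shift (the known isomerisation of Baylis–Hillman acetates) give the more stable tetrasubstituted butenolide with the acetate on C13; C7 becomes sp2 and C6 is untouched.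

Step 12
Reactants: 18 (3S,4Z,6R)-3,13-diacetoxy-1-oxogermacra-4,7(11),10(14)-trien-12,6-olide
Product: 19 (1R,3S,4Z,6R)-3,13-diacetoxy-1-hydroxygermacra-4,7(11),10(14)-trien-12,6-olide
Conditions: (S)-Me-CBS oxazaborolidine (1 equiv), catecholborane, toluene, −78 °C; then MeOH
Reagents that add atoms: none
Why: Corey–Bakshi–Shibata reduction: the (S)-oxazaborolidine binds the ketone with the alkenyl group as the large substituent and delivers hydride in a 1,2 sense to give the (1R)-alcohol, leaving lactone and acetates intact.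

**Compound list**

1 | 3-(hydroxymethyl)but-3-en-2-one | CC(=O)C(=C)CO | starting material
2 | 3-(bromomethyl)but-3-en-2-one | CC(=O)C(=C)CBr | intermediate
3 | 3-[(methanesulfonyl)methyl]but-3-en-2-one | CC(=O)C(=C)CS(C)(=O)=O | intermediate
4 | (2Z)-3-iodo-2-methylprop-2-en-1-ol | OC/C(C)=C\I | starting material
5 | (2Z)-3-iodo-2-methylprop-2-enal | O=C/C(C)=C\I | intermediate
6 | (1Z,3S)-3-hydroxy-1-iodo-6-[(methanesulfonyl)methyl]-2-methylhepta-1,6-dien-5-one | I/C=C(/C)[C@@H](O)CC(=O)C(=C)CS(C)(=O)=O | intermediate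
7 | (1Z,3S)-1-iodo-6-[(methanesulfonyl)methyl]-2-methyl-5-oxohepta-1,6-dien-3-yl acetate | I/C=C(/C)[C@@H](OC(C)=O)CC(=O)C(=C)CS(C)(=O)=O | intermediate
8 | ethynyltrimethylsilane | C#C[Si](C)(C)C | starting material
9 | carbon monoxide | [C-]#[O+] | starting material
10 | (4Z,6S)-9-[(methanesulfonyl)methyl]-5-methyl-3,8-dioxo-1-(trimethylsilyl)deca-4,9-dien-1-yn-6-yl acetate | C[Si](C)(C)C#CC(=O)/C=C(/C)[C@@H](OC(C)=O)CC(=O)C(=C)CS(C)(=O)=O | intermediate
11 | (3R,4Z,6S)-3-hydroxy-9-[(methanesulfonyl)methyl]-5-methyl-8-oxo-1-(trimethylsilyl)deca-4,9-dien-1-yn-6-yl acetate | C[Si](C)(C)C#C[C@H](O)/C=C(/C)[C@@H](OC(C)=O)CC(=O)C(=C)CS(C)(=O)=O | intermediate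
12 | acryloyl chloride | C=CC(Cl)=O | starting material
13 | (3R,4Z,6S)-6-acetoxy-9-[(methanesulfonyl)methyl]-5-methyl-8-oxo-1-(trimethylsilyl)deca-4,9-dien-1-yn-3-yl prop-2-enoate | C[Si](C)(C)C#C[C@H](OC(=O)C=C)/C=C(/C)[C@@H](OC(C)=O)CC(=O)C(=C)CS(C)(=O)=O | intermediate
14 | (3R,4Z,6S)-6-acetoxy-1-bromo-9-[(methanesulfonyl)methyl]-5-methyl-8-oxodeca-4,9-dien-1-yn-3-yl prop-2-enoate | BrC#C[C@H](OC(=O)C=C)/C=C(/C)[C@@H](OC(C)=O)CC(=O)C(=C)CS(C)(=O)=O | intermediate
15 | (3R,4Z,6S)-6-acetoxy-1-bromo-9-[(methanesulfonyl)methyl]-5-methyl-2,8-dioxodeca-4,9-dien-3-yl prop-2-enoate | BrCC(=O)[C@H](OC(=O)C=C)/C=C(/C)[C@@H](OC(C)=O)CC(=O)C(=C)CS(C)(=O)=O | intermediate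
16 | (1R,2Z,4S)-4-acetoxy-3-methyl-7-methylidene-6,10-dioxocyclodec-2-en-1-yl prop-2-enoate | C=C1CCC(=O)[C@H](OC(=O)C=C)/C=C(/C)[C@@H](OC(C)=O)CC1=O | intermediate
17 | (3S,4Z,6R)-3-acetoxy-7-hydroxy-1-oxogermacra-4,10(14),11(13)-trien-12,6-olide (C7 epimers) | C=C1CCC2(O)C(=C)C(=O)O[C@@H]2/C=C(/C)[C@@H](OC(C)=O)CC1=O | intermediate
18 | (3S,4Z,6R)-3,13-diacetoxy-1-oxogermacra-4,7(11),10(14)-trien-12,6-olide | C=C1CCC2=C(COC(C)=O)C(=O)O[C@@H]2/C=C(/C)[C@@H](OC(C)=O)CC1=O | intermediate
19 | (1R,3S,4Z,6R)-3,13-diacetoxy-1-hydroxygermacra-4,7(11),10(14)-trien-12,6-olide | C=C1CCC2=C(COC(C)=O)C(=O)O[C@@H]2/C=C(/C)[C@@H](OC(C)=O)C[C@H]1O | target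

**Step count and risks**

Total steps: 12. Longest linear sequence: 11 steps (from 4 to 19; the branch from 1 is equally long).

The three steps most likely to fail:

Step 9. A ten-membered ring is at the lower limit for radical macrocyclisation, and the tin chain may break down in favour of oligomers. The fallback sets out from 15 and closes the same C8–C9 bond by ionic chemistry: Zn, CuI (cat.) and TMSCl in THF at high dilution make the C8 zinc enolate, which adds in conjugate fashion to the sulfonyl enone and then expels methanesulfinate (Reformatsky-type Michael addition–elimination). This gives 16 directly, where the route resumes, and makes no new compound.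

Step 10. A ketone is a sluggish Baylis–Hillman acceptor, and the C6 hydrogen next to the ketone in 16 can epimerise. The fallback sets out from 16 and uses a Lewis-acid halo-aldol instead of nucleophilic catalysis. MgI2 in CH2Cl2 at −40 °C adds iodide to the acrylate and the magnesium enolate closes onto the C7 ketone to give the iodomethyl hydroxy lactone F1. AgOAc in AcOH then exchanges iodide for acetate to give the acetoxymethyl hydroxy lactone F2. Burgess reagent dehydrates the tertiary alcohol towards C11, and the route is rejoined at 18, so steps 10 and 11 are both replaced.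

Step 5. The palladium catalyst may ionise the allyl sulfone, and the amine base may eliminate the β-acetoxy ketone. The fallback sets out from 7 and replaces carbonylation by addition and oxidation. CrCl2 with NiCl2 (cat.) in DMSO/THF couples the vinyl iodide with 3-(trimethylsilyl)prop-2-ynal (Nozaki–Hiyama–Kishi reaction) to give the epimeric propargylic alcohols F3. Dess–Martin periodinane then oxidises them to ynone 10, where the route resumes and step 6 sets C6.

Further compounds
F0 | step 9 | none | none
F1 | step 10 | (3S,4Z,6R)-3-acetoxy-7-hydroxy-13-iodo-1-oxogermacra-4,10(14)-dien-12,6-olide (C7 and C11 epimers) | C=C1CCC2(O)C(CI)C(=O)O[C@@H]2/C=C(/C)[C@@H](OC(C)=O)CC1=O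
F2 | step 10 | (3S,4Z,6R)-3,13-diacetoxy-7-hydroxy-1-oxogermacra-4,10(14)-dien-12,6-olide (C7 and C11 epimers) | C=C1CCC2(O)C(COC(C)=O)C(=O)O[C@@H]2/C=C(/C)[C@@H](OC(C)=O)CC1=O
F3 | step 5 | (4Z,6S)-3-hydroxy-9-[(methanesulfonyl)methyl]-5-methyl-8-oxo-1-(trimethylsilyl)deca-4,9-dien-1-yn-6-yl acetate (both C3 epimers) | C[Si](C)(C)C#CC(O)/C=C(/C)[C@@H](OC(C)=O)CC(=O)C(=C)CS(C)(=O)=O
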